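## Retrosynthetic overview

- The target is fisetinidol-(4α→6)-fisetinidol-(4α→6)-catechin with a third fisetinidol bonded (4α→8). Unit C comes from (+)-catechin with its C2/C3 centres, and units D, B and A are grown on it in that order.
- Feature used: in each fisetinidol unit the ring oxygen O1 and the aryl-bearing C4 are ortho on the benzo ring. O1–C8a–C4a–C4 is therefore an o-quinone methide, and C2–C3 (2-aryl, 3-oxygen, trans) is an (E)-styrene whose C3 oxygen is carried as boron.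
- Disconnections per unit: C3–C4 and O1–C2 by [4+2] cycloaddition; the C4–aryl bond to the lower unit by aryl-metal addition to a salicylaldehyde; C3–O from C3–B.
- Ring order: pyran ring of D on catechin C8 (step 8), pyran ring of B on catechin C6 (step 14), pyran ring of A on C6 of unit B (step 18); the sixteen benzyl ethers are removed last.

Key step: step 8

Assumption: one enantiomer of the phosphoric acid is taken to give the required facial sense; this diene–dienophile pair has no direct precedent, and the handedness of the acid for steps 8, 14 and 18 is chosen from the preference shown in step 8.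

## Route

Step 1
Reactants: 1 (+)-catechin
Product: 2 5,7,3′,4′-tetra-O-benzyl-(+)-catechin
Conditions: BnBr (4.4 equiv), K2CO3, DMF, 0 °C → rt
Reagents that add atoms: benzyl bromide (BrCc1ccccc1)
Why: Williamson ether synthesis in which carbonate deprotonates only the four phenols, so the secondary alcohol and the C2/C3 centres are untouched.

Step 2
Reactants: 2 5,7,3′,4′-tetra-O-benzyl-(+)-catechin
Product: 3 3,5,7,3′,4′-penta-O-benzyl-(+)-catechin
Conditions: NaH, BnBr, DMF, 0 °C → rt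
Reagents that add atoms: benzyl bromide (BrCc1ccccc1)
Why: Williamson etherification of the secondary alkoxide; no free phenoxide remains, so base-induced opening of the pyran ring and C2 epimerisation cannot occur.

Step 3
Reactants: 3 3,5,7,3′,4′-penta-O-benzyl-(+)-catechin
Product: 4 8-iodo-penta-O-benzylcatechin
Conditions: N-iodosuccinimide (1.05 equiv), DMF, 0 °C → rt, dark
Reagents that add atoms: N-iodosuccinimide (O=C1CCC(=O)N1I)
Why: electrophilic aromatic substitution on the phloroglucinol-type ring, where C8 reacts before C6 as in the established C8 halogenation of benzylated catechins.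

Step 4
Reactants: 4 8-iodo-penta-O-benzylcatechin
Product: 5 6-bromo-8-iodo-penta-O-benzylcatechin
Conditions: N-bromosuccinimide (1.05 equiv), CH2Cl2, −20 → 0 °C
Reagents that add atoms: N-bromosuccinimide (O=C1CCC(=O)N1Br)
Why: electrophilic aromatic bromination at C6, the only position still activated by three oxygens, which installs the handle for unit B.

Step 5
Reactants: 6 4-benzyloxy-2-hydroxybenzaldehyde
Product: 7 4-benzyloxy-2-(tert-butyldimethylsilyloxy)benzaldehyde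
Conditions: TBSCl, imidazole, DMF, rt
Reagents that add atoms: tert-butyldimethylsilyl chloride (CC(C)(C)[Si](C)(C)Cl)
Why: O-silylation masks the acidic phenol so that the aldehyde can take up one equivalent of aryl-metal.

Step 6
Reactants: 8 3,4-dibenzyloxybenzaldehyde
Product: 9 (E)-2-(3,4-dibenzyloxyphenyl)vinylboronic acid pinacol ester
Conditions: CH2(Bpin)2 (1.2 equiv), lithium 2,2,6,6-tetramethylpiperidide (1.2 equiv), THF, 0 °C; then 8, −78 °C → rt
Reagents that add atoms: bis(pinacolatoboryl)methane (CC1(C)OB(CB2OC(C)(C)C(C)(C)O2)OC1(C)C)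
Why: boron–Wittig olefination, in which the α-boryl carbanion adds to the aldehyde and syn elimination of the boron–oxygen pair gives the E-alkenylboronate.

Step 7
Reactants: 5 6-bromo-8-iodo-penta-O-benzylcatechin; 7 4-benzyloxy-2-(tert-butyldimethylsilyloxy)benzaldehyde
Product: 12 8-[(4-benzyloxy-2-hydroxyphenyl)hydroxymethyl]-6-bromo-penta-O-benzylcatechin (both carbinol epimers), via arylmagnesium chloride 10 (not isolated), via silyl ether carbinol 11 (not isolated)
Conditions: iPrMgCl·LiCl (1.1 equiv), THF, −20 → 0 °C; then 7, 0 °C; then AcOH, Bu4NF, 0 °C → rt; filtration through Et3N-deactivated silica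
Reagents that add atoms: none
Why: iodine–magnesium exchange is much faster at the aryl iodide than at the aryl bromide, the Grignard addition to the aldehyde forms the C8–C bond, and buffered fluoride removes the silyl group wherever it sits after a possible O-to-O shift; the carbinol centre is formed unselectively and is destroyed in step 8.

Step 8
Reactants: 12 8-[(4-benzyloxy-2-hydroxyphenyl)hydroxymethyl]-6-bromo-penta-O-benzylcatechin; 9 (E)-2-(3,4-dibenzyloxyphenyl)vinylboronic acid pinacol ester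
Product: 14 6-bromo-penta-O-benzylcatechin carrying at C8 the 7,3′,4′-tri-O-benzyl-3-deoxy-3-(pinacolatoboryl)fisetinidol-4α-yl unit D (2,3-trans-3,4-trans), via o-quinone methide 13 (not isolated)
Conditions: 9 (1.5 equiv), 3,3′-bis(2,4,6-triisopropylphenyl)-1,1′-binaphthyl-2,2′-diyl hydrogen phosphate [TRIP] (10 mol %; whichever enantiomer delivers 14), 5 Å molecular sieves, toluene, 0 °C → rt
Reagents that add atoms: none
Why: Proposed new method: the phosphoric acid protonates the doubly benzylic hydroxyl of 12 and, with the free phenol, releases water to give the hydrogen-bonded (E)-o-quinone methide 13, whose oxa-diene O1=C8a–C4a=C4 is attacked at C4 by the boron-bearing carbon of 9 (C3–C4) while the developing 3,4-dibenzyloxybenzyl cation is captured by the quinone methide oxygen (O1–C2). The closest known reaction type is the chiral phosphoric acid catalysed inverse-demand hetero-Diels–Alder reaction of in situ o-quinone methides with styrenes to 2,4-cis-chromans; new here are the pinacolboryl group on the styrene β-carbon and the di-ortho-oxygenated catechin ring on the methide carbon. The pyran ring of unit D, the only ring formed, closes by this asynchronous [4+2] cycloaddition. C2 and C3 are set trans by suprafacial transfer of the E geometry of 9, C4 is set cis to the C2 aryl group (hence trans to boron) by endo approach of the styryl aryl group to the E-methide, and the absolute sense of all three is set by the binaphthyl phosphate bound to the quinone methide oxygen, since the catechin centres lie far from the reacting carbons. The step needs the regiochemistry aryl on C2 and boron on C3, which the cation-stabilising 3,4-dibenzyloxyphenyl group and the weakly Lewis acidic pinacol ester (no alkenyl transfer through a boron ate complex) should secure, and it needs ring closure to outrun loss of boron from the β-boryl cation, which the phenoxide oxygen held in the same ion pair should secure. Ionisation of 12 should be easy because the 4-benzyloxy group is para to the methide-bearing ring carbon and the trialkoxyaryl group is attached to the methide carbon itself, and the molecular sieves take up the water.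

Step 9
Reactants: 14 boronate cycloadduct
Product: 15 7,3′,4′-tri-O-benzylfisetinidol-(4α→8)-6-bromo-penta-O-benzylcatechin (3-OH of unit D free)
Conditions: NaBO3·4H2O, THF/H2O (1:1), rt
Reagents that add atoms: sodium perborate ([Na+].[O-]OB=O)
Why: boronate oxidation by 1,2-migration of C3 from boron to oxygen with retention, giving the 3-hydroxyl trans to both aryl groups; β-aryloxy boron compounds of exactly this kind are oxidised without ring opening in the hydroboration–oxidation of flav-3-enes.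

Step 10
Reactants: 15 7,3′,4′-tri-O-benzylfisetinidol-(4α→8)-6-bromo-penta-O-benzylcatechin
Product: 16 tetra-O-benzylfisetinidol-(4α→8)-6-bromo-penta-O-benzylcatechin
Conditions: NaH, BnBr, Bu4NI (cat.), DMF, 0 °C → rt
Reagents that add atoms: benzyl bromide (BrCc1ccccc1)
Why: Williamson etherification of the equatorial secondary alkoxide removes the only acidic proton before the bromine–lithium exchange.

Step 11
Reactants: 17 5-bromo-2,4-dihydroxybenzaldehyde
Product: 18 4-benzyloxy-5-bromo-2-hydroxybenzaldehyde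
Conditions: BnBr (1.0 equiv), NaHCO3, KI (cat.), MeCN, 80 °C
Reagents that add atoms: benzyl bromide (BrCc1ccccc1)
Why: Williamson etherification selective for the 4-hydroxyl, which is the more acidic one, while the 2-hydroxyl is held in a hydrogen bond to the aldehyde.

Step 12
Reactants: 18 4-benzyloxy-5-bromo-2-hydroxybenzaldehyde
Product: 19 4-benzyloxy-5-bromo-2-(tert-butyldimethylsilyloxy)benzaldehyde
Conditions: TBSCl, imidazole, DMF, rt
Reagents that add atoms: tert-butyldimethylsilyl chloride (CC(C)(C)[Si](C)(C)Cl)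
Why: O-silylation of the phenol, as in step 5.

Step 13
Reactants: 16 tetra-O-benzylfisetinidol-(4α→8)-6-bromo-penta-O-benzylcatechin; 19 4-benzyloxy-5-bromo-2-(tert-butyldimethylsilyloxy)benzaldehyde
Product: 22 tetra-O-benzylfisetinidol-(4α→8)-penta-O-benzylcatechin carrying at catechin C6 the (4-benzyloxy-5-bromo-2-hydroxyphenyl)hydroxymethyl group (both carbinol epimers), via aryllithium 20 (not isolated), via silyl ether carbinol 21 (not isolated)
Conditions: n-BuLi (1.05 equiv), THF, −78 °C; then 19, −78 → −40 °C; then AcOH, Bu4NF, 0 °C → rt; filtration through Et3N-deactivated silica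
Reagents that add atoms: none
Why: bromine–lithium exchange at the bromide flanked by two benzyloxy groups is fast at −78 °C, carbonyl addition of the aryllithium outruns exchange with the aryl bromide of 19, and buffered fluoride frees the phenol.

Step 14
Reactants: 22 carbinol at catechin C6; 9 (E)-2-(3,4-dibenzyloxyphenyl)vinylboronic acid pinacol ester
Product: 24 6-bromo-7,3′,4′-tri-O-benzyl-3-deoxy-3-(pinacolatoboryl)fisetinidol-(4α→6)-[tetra-O-benzylfisetinidol-(4α→8)]-penta-O-benzylcatechin, via o-quinone methide 23 (not isolated)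
Conditions: 9 (2 equiv), TRIP (10 mol %; enantiomer chosen to give 24), 5 Å molecular sieves, toluene, rt
Reagents that add atoms: none
Why: Proposed new method: as in step 8, acid-induced loss of water gives the hydrogen-bonded E-o-quinone methide 23, and the boron-bearing carbon of 9 attacks its methide carbon with ring closure through oxygen, an asynchronous inverse-demand hetero-Diels–Alder reaction whose closest known type is the chiral phosphoric acid catalysed [4+2] of o-quinone methides with styrenes; the E-alkene gives 2,3-trans, endo approach gives 2,4-cis, the catalyst chooses the face, and the bromine para to the quinone methide oxygen is a spectator that becomes C6–Br of unit B.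

Step 15
Reactants: 24 trimer boronate
Product: 25 6-bromo-7,3′,4′-tri-O-benzylfisetinidol-(4α→6)-[tetra-O-benzylfisetinidol-(4α→8)]-penta-O-benzylcatechin (3-OH of unit B free)
Conditions: NaBO3·4H2O, THF/H2O (1:1), rt
Reagents that add atoms: sodium perborate ([Na+].[O-]OB=O)
Why: boronate oxidation with retention at C3 of unit B, as in step 9.

Step 16
Reactants: 25 trimer alcohol
Product: 26 6-bromo-tetra-O-benzylfisetinidol-(4α→6)-[tetra-O-benzylfisetinidol-(4α→8)]-penta-O-benzylcatechin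
Conditions: NaH, BnBr, Bu4NI (cat.), DMF, 0 °C → rt
Reagents that add atoms: benzyl bromide (BrCc1ccccc1)
Why: Williamson etherification, as in step 10.

Step 17
Reactants: 26 trimer bromide; 7 4-benzyloxy-2-(tert-butyldimethylsilyloxy)benzaldehyde
Product: 29 trimer carrying at C6 of unit B the (4-benzyloxy-2-hydroxyphenyl)hydroxymethyl group (both carbinol epimers), via aryllithium 27 (not isolated), via silyl ether carbinol 28 (not isolated)
Conditions: n-BuLi (1.05 equiv), THF, −78 °C; then 7, −78 → −40 °C; then AcOH, Bu4NF, 0 °C → rt; filtration through Et3N-deactivated silica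
Reagents that add atoms: none
Why: bromine–lithium exchange at the single aryl bromide (ortho to a benzyloxy group), aryllithium addition to the aldehyde and fluoride desilylation, as in step 13.

Step 18
Reactants: 29 carbinol at C6 of unit B; 9 (E)-2-(3,4-dibenzyloxyphenyl)vinylboronic acid pinacol ester
Product: 31 7,3′,4′-tri-O-benzyl-3-deoxy-3-(pinacolatoboryl)fisetinidol-(4α→6)-tetra-O-benzylfisetinidol-(4α→6)-[tetra-O-benzylfisetinidol-(4α→8)]-penta-O-benzylcatechin, via o-quinone methide 30 (not isolated)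
Conditions: 9 (2 equiv), TRIP (10 mol %; enantiomer chosen to give 31), 5 Å molecular sieves, toluene, rt
Reagents that add atoms: none
Why: Proposed new method: the same acid-induced dehydration to the E-o-quinone methide 30 and asynchronous inverse-demand hetero-Diels–Alder addition of the boryl styrene as in step 8 (closest known type: chiral phosphoric acid catalysed o-quinone methide/styrene [4+2]); the methide carbon now carries the less hindered ring of unit B, whose ortho benzyloxy group and para ring oxygen still stabilise the cation, and the E-alkene, endo approach and catalyst again set 2,3-trans, 2,4-cis and the face.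

Step 19
Reactants: 31 tetramer boronate
Product: 32 hexadeca-O-benzyl tetramer with free 3-OH in unit A
Conditions: NaBO3·4H2O, THF/H2O (1:1), rt
Reagents that add atoms: sodium perborate ([Na+].[O-]OB=O)
Why: boronate oxidation with retention at C3 of unit A, as in step 9.

Step 20
Reactants: 32 hexadeca-O-benzyl tetramer
Product: 33 fisetinidol-(4α→6)-fisetinidol-(4α→6)-[fisetinidol-(4α→8)]-catechin (target)
Conditions: H2 (1 atm), Pd(OH)2/C, THF/MeOH/H2O, rt
Reagents that add atoms: none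
Why: catalytic hydrogenolysis cleaves all sixteen benzyl ethers under neutral conditions that leave the interflavanyl C–C bonds and all stereocentres untouched.

## Compound list

1 | (+)-catechin, (2R,3S) | Oc1cc(O)c2c(c1)O[C@H](c1ccc(O)c(O)c1)[C@@H](O)C2 | starting material
2 | 5,7,3′,4′-tetra-O-benzyl-(+)-catechin | c1c(OCc9ccccc9)c2c(cc1OCc9ccccc9)O[C@H](c6ccc(OCc9ccccc9)c(OCc9ccccc9)c6)[C@@H](O)C2 | intermediate
3 | 3,5,7,3′,4′-penta-O-benzyl-(+)-catechin | c1c(OCc9ccccc9)c2c(cc1OCc9ccccc9)O[C@H](c6ccc(OCc9ccccc9)c(OCc9ccccc9)c6)[C@@H](OCc9ccccc9)C2 | intermediate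
4 | 8-iodo-penta-O-benzylcatechin | c1c(OCc9ccccc9)c2c(c(I)c1OCc9ccccc9)O[C@H](c6ccc(OCc9ccccc9)c(OCc9ccccc9)c6)[C@@H](OCc9ccccc9)C2 | intermediate
5 | 6-bromo-8-iodo-penta-O-benzylcatechin | Brc1c(OCc9ccccc9)c2c(c(I)c1OCc9ccccc9)O[C@H](c6ccc(OCc9ccccc9)c(OCc9ccccc9)c6)[C@@H](OCc9ccccc9)C2 | intermediate
6 | 4-benzyloxy-2-hydroxybenzaldehyde | O=Cc1ccc(OCc2ccccc2)cc1O | starting material
7 | 4-benzyloxy-2-(tert-butyldimethylsilyloxy)benzaldehyde | O=Cc1ccc(OCc2ccccc2)cc1O[Si](C)(C)C(C)(C)C | intermediate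
8 | 3,4-dibenzyloxybenzaldehyde | O=Cc1ccc(OCc2ccccc2)c(OCc2ccccc2)c1 | starting material
9 | (E)-2-(3,4-dibenzyloxyphenyl)vinylboronic acid pinacol ester | CC1(C)OB(/C=C/c2ccc(OCc3ccccc3)c(OCc3ccccc3)c2)OC1(C)C | intermediate
10 | (6-bromo-penta-O-benzylcatechin-8-yl)magnesium chloride | Brc1c(OCc9ccccc9)c2c(c([Mg]Cl)c1OCc9ccccc9)O[C@H](c6ccc(OCc9ccccc9)c(OCc9ccccc9)c6)[C@@H](OCc9ccccc9)C2 | intermediate
11 | 6-bromo-8-[(4-benzyloxy-2-(tert-butyldimethylsilyloxy)phenyl)hydroxymethyl]-penta-O-benzylcatechin (carbinol epimers) | Brc1c(OCc9ccccc9)c2c(c(C(O)c4ccc(OCc9ccccc9)cc4O[Si](C)(C)C(C)(C)C)c1OCc9ccccc9)O[C@H](c6ccc(OCc9ccccc9)c(OCc9ccccc9)c6)[C@@H](OCc9ccccc9)C2 | intermediate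
12 | 8-[(4-benzyloxy-2-hydroxyphenyl)hydroxymethyl]-6-bromo-penta-O-benzylcatechin (carbinol epimers) | Brc1c(OCc9ccccc9)c2c(c(C(O)c4ccc(OCc9ccccc9)cc4O)c1OCc9ccccc9)O[C@H](c6ccc(OCc9ccccc9)c(OCc9ccccc9)c6)[C@@H](OCc9ccccc9)C2 | intermediate
13 | (E)-o-quinone methide from 12: 3-benzyloxy-6-[(6-bromo-penta-O-benzylcatechin-8-yl)methylidene]cyclohexa-2,4-dienone | Brc1c(OCc9ccccc9)c2c(c(/C=C4\C=CC(OCc9ccccc9)=CC4=O)c1OCc9ccccc9)O[C@H](c6ccc(OCc9ccccc9)c(OCc9ccccc9)c6)[C@@H](OCc9ccccc9)C2 | intermediate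
14 | 6-bromo-penta-O-benzylcatechin carrying at C8 the 7,3′,4′-tri-O-benzyl-3-deoxy-3-(pinacolatoboryl)fisetinidol-4α-yl unit D (2,3-trans-3,4-trans) | Brc1c(OCc9ccccc9)c2c(c([C@@H]3c4ccc(OCc9ccccc9)cc4O[C@H](c6ccc(OCc9ccccc9)c(OCc9ccccc9)c6)[C@H]3B7OC(C)(C)C(C)(C)O7)c1OCc9ccccc9)O[C@H](c6ccc(OCc9ccccc9)c(OCc9ccccc9)c6)[C@@H](OCc9ccccc9)C2 | intermediate
15 | 7,3′,4′-tri-O-benzylfisetinidol-(4α→8)-6-bromo-penta-O-benzylcatechin | Brc1c(OCc9ccccc9)c2c(c([C@@H]3c4ccc(OCc9ccccc9)cc4O[C@H](c6ccc(OCc9ccccc9)c(OCc9ccccc9)c6)[C@H]3O)c1OCc9ccccc9)O[C@H](c6ccc(OCc9ccccc9)c(OCc9ccccc9)c6)[C@@H](OCc9ccccc9)C2 | intermediate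
16 | tetra-O-benzylfisetinidol-(4α→8)-6-bromo-penta-O-benzylcatechin | Brc1c(OCc9ccccc9)c2c(c([C@@H]3c4ccc(OCc9ccccc9)cc4O[C@H](c6ccc(OCc9ccccc9)c(OCc9ccccc9)c6)[C@H]3OCc9ccccc9)c1OCc9ccccc9)O[C@H](c6ccc(OCc9ccccc9)c(OCc9ccccc9)c6)[C@@H](OCc9ccccc9)C2 | intermediate
17 | 5-bromo-2,4-dihydroxybenzaldehyde | O=Cc1cc(Br)c(O)cc1O | starting material
18 | 4-benzyloxy-5-bromo-2-hydroxybenzaldehyde | O=Cc1cc(Br)c(OCc2ccccc2)cc1O | intermediate
19 | 4-benzyloxy-5-bromo-2-(tert-butyldimethylsilyloxy)benzaldehyde | O=Cc1cc(Br)c(OCc2ccccc2)cc1O[Si](C)(C)C(C)(C)C | intermediate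
20 | 6-lithio derivative of 16 (lithium in place of bromine at catechin C6) | [Li]c1c(OCc9ccccc9)c2c(c([C@@H]3c4ccc(OCc9ccccc9)cc4O[C@H](c6ccc(OCc9ccccc9)c(OCc9ccccc9)c6)[C@H]3OCc9ccccc9)c1OCc9ccccc9)O[C@H](c6ccc(OCc9ccccc9)c(OCc9ccccc9)c6)[C@@H](OCc9ccccc9)C2 | intermediate
21 | tetra-O-benzylfisetinidol-(4α→8)-penta-O-benzylcatechin with (4-benzyloxy-5-bromo-2-(tert-butyldimethylsilyloxy)phenyl)hydroxymethyl at catechin C6 (carbinol epimers) | OC(c5cc(Br)c(OCc9ccccc9)cc5O[Si](C)(C)C(C)(C)C)c1c(OCc9ccccc9)c2c(c([C@@H]3c4ccc(OCc9ccccc9)cc4O[C@H](c6ccc(OCc9ccccc9)c(OCc9ccccc9)c6)[C@H]3OCc9ccccc9)c1OCc9ccccc9)O[C@H](c6ccc(OCc9ccccc9)c(OCc9ccccc9)c6)[C@@H](OCc9ccccc9)C2 | intermediate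
22 | tetra-O-benzylfisetinidol-(4α→8)-penta-O-benzylcatechin with (4-benzyloxy-5-bromo-2-hydroxyphenyl)hydroxymethyl at catechin C6 (carbinol epimers) | OC(c5cc(Br)c(OCc9ccccc9)cc5O)c1c(OCc9ccccc9)c2c(c([C@@H]3c4ccc(OCc9ccccc9)cc4O[C@H](c6ccc(OCc9ccccc9)c(OCc9ccccc9)c6)[C@H]3OCc9ccccc9)c1OCc9ccccc9)O[C@H](c6ccc(OCc9ccccc9)c(OCc9ccccc9)c6)[C@@H](OCc9ccccc9)C2 | intermediate
23 | (E)-o-quinone methide from 22 (3-benzyloxy-4-bromo-6-arylmethylidene-cyclohexa-2,4-dienone on catechin C6) | O=C5C=C(OCc9ccccc9)C(Br)=C/C5=C\c1c(OCc9ccccc9)c2c(c([C@@H]3c4ccc(OCc9ccccc9)cc4O[C@H](c6ccc(OCc9ccccc9)c(OCc9ccccc9)c6)[C@H]3OCc9ccccc9)c1OCc9ccccc9)O[C@H](c6ccc(OCc9ccccc9)c(OCc9ccccc9)c6)[C@@H](OCc9ccccc9)C2 | intermediate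
24 | 6-bromo-7,3′,4′-tri-O-benzyl-3-deoxy-3-(pinacolatoboryl)fisetinidol-(4α→6)-[tetra-O-benzylfisetinidol-(4α→8)]-penta-O-benzylcatechin | Brc5cc7c(cc5OCc9ccccc9)O[C@H](c6ccc(OCc9ccccc9)c(OCc9ccccc9)c6)[C@@H](B8OC(C)(C)C(C)(C)O8)[C@@H]7c1c(OCc9ccccc9)c2c(c([C@@H]3c4ccc(OCc9ccccc9)cc4O[C@H](c6ccc(OCc9ccccc9)c(OCc9ccccc9)c6)[C@H]3OCc9ccccc9)c1OCc9ccccc9)O[C@H](c6ccc(OCc9ccccc9)c(OCc9ccccc9)c6)[C@@H](OCc9ccccc9)C2 | intermediate
25 | 6-bromo-7,3′,4′-tri-O-benzylfisetinidol-(4α→6)-[tetra-O-benzylfisetinidol-(4α→8)]-penta-O-benzylcatechin | Brc5cc7c(cc5OCc9ccccc9)O[C@H](c6ccc(OCc9ccccc9)c(OCc9ccccc9)c6)[C@@H](O)[C@@H]7c1c(OCc9ccccc9)c2c(c([C@@H]3c4ccc(OCc9ccccc9)cc4O[C@H](c6ccc(OCc9ccccc9)c(OCc9ccccc9)c6)[C@H]3OCc9ccccc9)c1OCc9ccccc9)O[C@H](c6ccc(OCc9ccccc9)c(OCc9ccccc9)c6)[C@@H](OCc9ccccc9)C2 | intermediate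
26 | 6-bromo-tetra-O-benzylfisetinidol-(4α→6)-[tetra-O-benzylfisetinidol-(4α→8)]-penta-O-benzylcatechin | Brc5cc7c(cc5OCc9ccccc9)O[C@H](c6ccc(OCc9ccccc9)c(OCc9ccccc9)c6)[C@@H](OCc9ccccc9)[C@@H]7c1c(OCc9ccccc9)c2c(c([C@@H]3c4ccc(OCc9ccccc9)cc4O[C@H](c6ccc(OCc9ccccc9)c(OCc9ccccc9)c6)[C@H]3OCc9ccccc9)c1OCc9ccccc9)O[C@H](c6ccc(OCc9ccccc9)c(OCc9ccccc9)c6)[C@@H](OCc9ccccc9)C2 | intermediate
27 | 6-lithio derivative of 26 (lithium in place of bromine at C6 of unit B) | [Li]c5cc7c(cc5OCc9ccccc9)O[C@H](c6ccc(OCc9ccccc9)c(OCc9ccccc9)c6)[C@@H](OCc9ccccc9)[C@@H]7c1c(OCc9ccccc9)c2c(c([C@@H]3c4ccc(OCc9ccccc9)cc4O[C@H](c6ccc(OCc9ccccc9)c(OCc9ccccc9)c6)[C@H]3OCc9ccccc9)c1OCc9ccccc9)O[C@H](c6ccc(OCc9ccccc9)c(OCc9ccccc9)c6)[C@@H](OCc9ccccc9)C2 | intermediate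
28 | benzylated trimer with (4-benzyloxy-2-(tert-butyldimethylsilyloxy)phenyl)hydroxymethyl at C6 of unit B (carbinol epimers) | OC(c8ccc(OCc9ccccc9)cc8O[Si](C)(C)C(C)(C)C)c5cc7c(cc5OCc9ccccc9)O[C@H](c6ccc(OCc9ccccc9)c(OCc9ccccc9)c6)[C@@H](OCc9ccccc9)[C@@H]7c1c(OCc9ccccc9)c2c(c([C@@H]3c4ccc(OCc9ccccc9)cc4O[C@H](c6ccc(OCc9ccccc9)c(OCc9ccccc9)c6)[C@H]3OCc9ccccc9)c1OCc9ccccc9)O[C@H](c6ccc(OCc9ccccc9)c(OCc9ccccc9)c6)[C@@H](OCc9ccccc9)C2 | intermediate
29 | benzylated trimer with (4-benzyloxy-2-hydroxyphenyl)hydroxymethyl at C6 of unit B (carbinol epimers) | OC(c8ccc(OCc9ccccc9)cc8O)c5cc7c(cc5OCc9ccccc9)O[C@H](c6ccc(OCc9ccccc9)c(OCc9ccccc9)c6)[C@@H](OCc9ccccc9)[C@@H]7c1c(OCc9ccccc9)c2c(c([C@@H]3c4ccc(OCc9ccccc9)cc4O[C@H](c6ccc(OCc9ccccc9)c(OCc9ccccc9)c6)[C@H]3OCc9ccccc9)c1OCc9ccccc9)O[C@H](c6ccc(OCc9ccccc9)c(OCc9ccccc9)c6)[C@@H](OCc9ccccc9)C2 | intermediate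
30 | (E)-o-quinone methide from 29 (3-benzyloxy-6-arylmethylidene-cyclohexa-2,4-dienone on C6 of unit B) | O=C8C=C(OCc9ccccc9)C=C/C8=C\c5cc7c(cc5OCc9ccccc9)O[C@H](c6ccc(OCc9ccccc9)c(OCc9ccccc9)c6)[C@@H](OCc9ccccc9)[C@@H]7c1c(OCc9ccccc9)c2c(c([C@@H]3c4ccc(OCc9ccccc9)cc4O[C@H](c6ccc(OCc9ccccc9)c(OCc9ccccc9)c6)[C@H]3OCc9ccccc9)c1OCc9ccccc9)O[C@H](c6ccc(OCc9ccccc9)c(OCc9ccccc9)c6)[C@@H](OCc9ccccc9)C2 | intermediate
31 | 7,3′,4′-tri-O-benzyl-3-deoxy-3-(pinacolatoboryl)fisetinidol-(4α→6)-tetra-O-benzylfisetinidol-(4α→6)-[tetra-O-benzylfisetinidol-(4α→8)]-penta-O-benzylcatechin | c9ccccc9COc8ccc3c(c8)O[C@H](c6ccc(OCc9ccccc9)c(OCc9ccccc9)c6)[C@@H](B4OC(C)(C)C(C)(C)O4)[C@@H]3c5cc7c(cc5OCc9ccccc9)O[C@H](c6ccc(OCc9ccccc9)c(OCc9ccccc9)c6)[C@@H](OCc9ccccc9)[C@@H]7c1c(OCc9ccccc9)c2c(c([C@@H]3c4ccc(OCc9ccccc9)cc4O[C@H](c6ccc(OCc9ccccc9)c(OCc9ccccc9)c6)[C@H]3OCc9ccccc9)c1OCc9ccccc9)O[C@H](c6ccc(OCc9ccccc9)c(OCc9ccccc9)c6)[C@@H](OCc9ccccc9)C2 | intermediate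
32 | 7,3′,4′-tri-O-benzylfisetinidol-(4α→6)-tetra-O-benzylfisetinidol-(4α→6)-[tetra-O-benzylfisetinidol-(4α→8)]-penta-O-benzylcatechin (hexadeca-O-benzyl tetramer, 3-OH of unit A free) | c9ccccc9COc8ccc3c(c8)O[C@H](c6ccc(OCc9ccccc9)c(OCc9ccccc9)c6)[C@@H](O)[C@@H]3c5cc7c(cc5OCc9ccccc9)O[C@H](c6ccc(OCc9ccccc9)c(OCc9ccccc9)c6)[C@@H](OCc9ccccc9)[C@@H]7c1c(OCc9ccccc9)c2c(c([C@@H]3c4ccc(OCc9ccccc9)cc4O[C@H](c6ccc(OCc9ccccc9)c(OCc9ccccc9)c6)[C@H]3OCc9ccccc9)c1OCc9ccccc9)O[C@H](c6ccc(OCc9ccccc9)c(OCc9ccccc9)c6)[C@@H](OCc9ccccc9)C2 | intermediate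
33 | fisetinidol-(4α→6)-fisetinidol-(4α→6)-[fisetinidol-(4α→8)]-catechin (CNP0263622.1) | Oc1ccc2c(c1)O[C@H](c1ccc(O)c(O)c1)[C@@H](O)[C@@H]2c1cc2c(cc1O)O[C@H](c1ccc(O)c(O)c1)[C@@H](O)[C@@H]2c1c(O)c2c(c([C@@H]3c4ccc(O)cc4O[C@H](c4ccc(O)c(O)c4)[C@H]3O)c1O)O[C@H](c1ccc(O)c(O)c1)[C@@H](O)C2 | target

## Step count and risks

Total step count: 20. Longest linear sequence: 16 steps (1–4, 7–10, 13–20).

The three steps most likely to fail are the three cycloadditions.

**Step 8.** After the first C–C bond has formed, the β-boryl benzylic cation may lose boron (alkenyl transfer or protodeboronation) before oxygen closes the ring, leaving an open-chain allyl phenol. Face selection may also be weak, because the dienophile offers the phosphate no hydrogen-bond donor.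

Fallback (sets out from 3, comes back at 15): commercial (2R,3R)-fustin (O=C1c2ccc(O)cc2O[C@H](c2ccc(O)c(O)c2)[C@H]1O) is benzylated at its three phenols (BnBr, K2CO3, DMF) to 7,3′,4′-tri-O-benzylfustin F1. NaBH4 (THF/MeOH, 0 °C) reduces F1 to the 2,3-trans-3,4-trans flavan-3,4-diol 7,3′,4′-tri-O-benzylmollisacacidin F2. F2 is ionised at C4 with BF3·OEt2 (CH2Cl2, −40 → 0 °C) in the presence of an excess of 3. The Friedel–Crafts reaction of the flavan-4-yl cation with the phloroglucinol-type ring takes place at C8 and mainly trans to the C3 hydroxyl, to give 7,3′,4′-tri-O-benzylfisetinidol-(4α→8)-penta-O-benzylcatechin F3. N-Bromosuccinimide (CH2Cl2, −40 °C) then brominates the remaining phloroglucinol position C6, which is far more reactive than the resorcinol-type ring of unit D, and gives 15.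

**Step 14.** Ionisation should occur, but attack at the methide carbon is slowed by the two flanking benzyloxy groups and by unit D on the fully substituted ring, so the quinone methide may be lost to oligomerisation or to re-addition of water.

Fallback (sets out from 16, comes back at 25): bromine–lithium exchange on 16 (n-BuLi, THF, −78 °C) and quenching with MeOH gives tetra-O-benzylfisetinidol-(4α→8)-penta-O-benzylcatechin F4, whose only free phloroglucinol position is C6. 7,3′,4′-Tri-O-benzylmollisacacidin F2 (made as in the fallback to step 8) is brominated with N-bromosuccinimide at C6 of its resorcinol ring (para to the ring oxygen) to 6-bromo-7,3′,4′-tri-O-benzylmollisacacidin F5. BF3·OEt2 (CH2Cl2, −20 → 0 °C) ionises F5 at C4, and Friedel–Crafts attack by C6 of F4, trans to the C3 hydroxyl, gives 25.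

**Step 18.** With three flavan units around the methide carbon the catalyst may no longer dominate the facial choice, so the unit A diastereomers form together; the long exposure to acid that a slow reaction needs may also erode the material.

Fallback (sets out from 26, comes back at 32): 7,3′,4′-tri-O-benzylfustin F1 (made as in the fallback to step 8) is silylated (TBSOTf, 2,6-lutidine, CH2Cl2) to 3-O-tert-butyldimethylsilyl-7,3′,4′-tri-O-benzylfustin F6. The aryllithium 27, made from 26 as in step 17, is added to the C4 ketone of F6 (THF, −78 °C) to give the tertiary C4 carbinol tetramer F7. Ionic hydrogenation (Et3SiH, CF3CO2H, CH2Cl2, −40 °C) removes the tertiary hydroxyl; axial hydride delivery to the C4 cation should give the all-equatorial 3,4-trans product, the 3-O-silyl hexadeca-O-benzyl tetramer F8, although this sense is less secure than in the 2,3-cis series. Bu4NF (THF) then removes the silyl group to give 32. Regiochemistry is fixed by the position of the bromine in 26, and the configuration of unit A comes from fustin.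

Further compounds
F1 | step 8 | 7,3′,4′-tri-O-benzyl-(2R,3R)-fustin | O=C1c2ccc(OCc9ccccc9)cc2O[C@H](c6ccc(OCc9ccccc9)c(OCc9ccccc9)c6)[C@H]1O
F2 | step 8 | 7,3′,4′-tri-O-benzylmollisacacidin, 2,3-trans-3,4-trans flavan-3,4-diol | O[C@@H]3c4ccc(OCc9ccccc9)cc4O[C@H](c6ccc(OCc9ccccc9)c(OCc9ccccc9)c6)[C@H]3O
F3 | step 8 | 7,3′,4′-tri-O-benzylfisetinidol-(4α→8)-penta-O-benzylcatechin | c1c(OCc9ccccc9)c2c(c([C@@H]3c4ccc(OCc9ccccc9)cc4O[C@H](c6ccc(OCc9ccccc9)c(OCc9ccccc9)c6)[C@H]3O)c1OCc9ccccc9)O[C@H](c6ccc(OCc9ccccc9)c(OCc9ccccc9)c6)[C@@H](OCc9ccccc9)C2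
F4 | step 14 | tetra-O-benzylfisetinidol-(4α→8)-penta-O-benzylcatechin | c1c(OCc9ccccc9)c2c(c([C@@H]3c4ccc(OCc9ccccc9)cc4O[C@H](c6ccc(OCc9ccccc9)c(OCc9ccccc9)c6)[C@H]3OCc9ccccc9)c1OCc9ccccc9)O[C@H](c6ccc(OCc9ccccc9)c(OCc9ccccc9)c6)[C@@H](OCc9ccccc9)C2
F5 | step 14 | 6-bromo-7,3′,4′-tri-O-benzylmollisacacidin | O[C@@H]3c4cc(Br)c(OCc9ccccc9)cc4O[C@H](c6ccc(OCc9ccccc9)c(OCc9ccccc9)c6)[C@H]3O
F6 | step 18 | 3-O-tert-butyldimethylsilyl-7,3′,4′-tri-O-benzyl-(2R,3R)-fustin | O=C1c2ccc(OCc9ccccc9)cc2O[C@H](c6ccc(OCc9ccccc9)c(OCc9ccccc9)c6)[C@H]1O[Si](C)(C)C(C)(C)C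
F7 | step 18 | tertiary C4 carbinol tetramer (unit A: 4-hydroxy, 3-O-silyl; C4 epimers) | c9ccccc9COc8ccc3c(c8)O[C@H](c6ccc(OCc9ccccc9)c(OCc9ccccc9)c6)[C@@H](O[Si](C)(C)C(C)(C)C)C3(O)c5cc7c(cc5OCc9ccccc9)O[C@H](c6ccc(OCc9ccccc9)c(OCc9ccccc9)c6)[C@@H](OCc9ccccc9)[C@@H]7c1c(OCc9ccccc9)c2c(c([C@@H]3c4ccc(OCc9ccccc9)cc4O[C@H](c6ccc(OCc9ccccc9)c(OCc9ccccc9)c6)[C@H]3OCc9ccccc9)c1OCc9ccccc9)O[C@H](c6ccc(OCc9ccccc9)c(OCc9ccccc9)c6)[C@@H](OCc9ccccc9)C2
F8 | step 18 | 3-O-tert-butyldimethylsilyl hexadeca-O-benzyl tetramer (unit A 4α) | c9ccccc9COc8ccc3c(c8)O[C@H](c6ccc(OCc9ccccc9)c(OCc9ccccc9)c6)[C@@H](O[Si](C)(C)C(C)(C)C)[C@@H]3c5cc7c(cc5OCc9ccccc9)O[C@H](c6ccc(OCc9ccccc9)c(OCc9ccccc9)c6)[C@@H](OCc9ccccc9)[C@@H]7c1c(OCc9ccccc9)c2c(c([C@@H]3c4ccc(OCc9ccccc9)cc4O[C@H](c6ccc(OCc9ccccc9)c(OCc9ccccc9)c6)[C@H]3OCc9ccccc9)c1OCc9ccccc9)O[C@H](c6ccc(OCc9ccccc9)c(OCc9ccccc9)c6)[C@@H](OCc9ccccc9)C2
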